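**Retrosynthetic overview**
1. The target comes from one final hydrogenation that saturates a side-chain C=C and removes a para-O-benzyl group; the acetate is put on the hindered phenol just before, after acid removal of its MOM group.
2. The C15 alkenyl chain comes from an (E)-aryl enone by tosylhydrazone/catecholborane reductive deoxygenation (C=O removed, C=C shifted).
3. Key C–C bond (chain C1–C2): directed aldol of the kinetic lithium enolate of 2-tetradecanone with 5-(benzyloxy)-3-methoxy-2-(methoxymethoxy)benzaldehyde, then dehydration.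
4. The aldehyde comes from 5-bromovanillin by MOM protection, Baeyer–Villiger oxidation, benzylation and Br/Li exchange–formylation; this fixes early which oxygen becomes OAc and which OH.
5. No ring is formed; the benzene ring of 5-bromovanillin is carried through unchanged.

Assumption: the target has no stereocentre, so it is achiral and needs no enantiocontrol; 5-bromovanillin and 2-tetradecanone are taken as commercial.

**Route**

Step 1
Reactants: 1 5-bromovanillin (3-bromo-4-hydroxy-5-methoxybenzaldehyde); 2 chloromethyl methyl ether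
Product: 3 3-bromo-5-methoxy-4-(methoxymethoxy)benzaldehyde
Conditions: MOMCl, iPr2NEt, CH2Cl2, 0 °C to rt
Reagents that add atoms: chloromethyl methyl ether (MOMCl), COCCl
Why: O-alkylation (MOM acetal formation) of the acidic phenol gives a group that survives peracid, base and organolithium and is later removed by acid without touching a benzyl ether.

Step 2
Reactants: 3 3-bromo-5-methoxy-4-(methoxymethoxy)benzaldehyde; 4 3-chloroperoxybenzoic acid
Product: 6 3-bromo-5-methoxy-4-(methoxymethoxy)phenol, via aryl formate 5 (not isolated)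
Conditions: mCPBA, CH2Cl2, rt; then K2CO3 (cat.), MeOH, rt
Reagents that add atoms: 3-chloroperoxybenzoic acid (mCPBA), O=C(OO)c1cccc(Cl)c1
Why: Baeyer–Villiger (Dakin-type) oxidation, in which the para-alkoxy group favours aryl migration to the formate, followed by methanolysis to the phenol.

Step 3
Reactants: 6 3-bromo-5-methoxy-4-(methoxymethoxy)phenol; 7 benzyl bromide
Product: 8 5-(benzyloxy)-1-bromo-3-methoxy-2-(methoxymethoxy)benzene
Conditions: BnBr, K2CO3, DMF, rt
Reagents that add atoms: benzyl bromide, BrCc1ccccc1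
Why: Williamson ether synthesis on the only free, unhindered phenol places the hydrogenolysable group on the oxygen that ends as the free OH.

Step 4
Reactants: 8 5-(benzyloxy)-1-bromo-3-methoxy-2-(methoxymethoxy)benzene; 9 N,N-dimethylformamide
Product: 11 5-(benzyloxy)-3-methoxy-2-(methoxymethoxy)benzaldehyde, via aryllithium 10 (not isolated)
Conditions: n-BuLi, THF, −78 °C; DMF, −78 to 0 °C; aq. NH4Cl
Reagents that add atoms: N,N-dimethylformamide, CN(C)C=O
Why: Bromine–lithium exchange (fast at −78 °C, aryllithium chelated by the ortho OMOM) followed by Bouveault-type formylation with DMF.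

Step 5
Reactants: 11 5-(benzyloxy)-3-methoxy-2-(methoxymethoxy)benzaldehyde; 12 2-tetradecanone
Product: 14 rac-1-[5-(benzyloxy)-3-methoxy-2-(methoxymethoxy)phenyl]-1-hydroxypentadecan-3-one, via lithium enolate 13 (not isolated)
Conditions: LiN(iPr)2 (LDA), THF, −78 °C, 12; then 11, −78 °C; AcOH quench at −78 °C
Reagents that add atoms: 2-tetradecanone, CCCCCCCCCCCCC(C)=O
Why: Directed crossed aldol addition of the kinetic methyl-side enolate to a non-enolisable aldehyde (minor internal-enolate adduct removed by chromatography); the new carbinol centre is racemic and is destroyed in step 6.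

Step 6
Reactants: 14 rac-1-[5-(benzyloxy)-3-methoxy-2-(methoxymethoxy)phenyl]-1-hydroxypentadecan-3-one
Product: 16 (1E)-1-[5-(benzyloxy)-3-methoxy-2-(methoxymethoxy)phenyl]pentadec-1-en-3-one, via benzylic mesylate 15 (not isolated)
Conditions: MsCl, Et3N (excess), CH2Cl2, 0 °C to rt
Reagents that add atoms: none
Why: Mesylation and E1cB elimination complete the aldol condensation and give the conjugated, thermodynamically favoured E-enone.

Step 7
Reactants: 16 (1E)-1-[5-(benzyloxy)-3-methoxy-2-(methoxymethoxy)phenyl]pentadec-1-en-3-one; 17 4-methylbenzenesulfonohydrazide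
Product: 18 N'-[(1E)-1-[5-(benzyloxy)-3-methoxy-2-(methoxymethoxy)phenyl]pentadec-1-en-3-ylidene]-4-methylbenzenesulfonohydrazide
Conditions: TsNHNH2, MeOH, rt to 40 °C
Reagents that add atoms: 4-methylbenzenesulfonohydrazide, Cc1ccc(cc1)S(=O)(=O)NN
Why: Condensation of the ketone to its tosylhydrazone under neutral conditions (C=N geometry irrelevant), which the MOM and benzyl ethers tolerate.

Step 8
Reactants: 18 N'-[(1E)-1-[5-(benzyloxy)-3-methoxy-2-(methoxymethoxy)phenyl]pentadec-1-en-3-ylidene]-4-methylbenzenesulfonohydrazide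
Product: 21 5-(benzyloxy)-1-methoxy-2-(methoxymethoxy)-3-[(2E)-pentadec-2-en-1-yl]benzene, via N-boryl tosylhydrazine 19 (not isolated), via allylic diazene 20 (not isolated)
Conditions: catecholborane, CHCl3, 0 °C to rt; then NaOAc·3H2O, reflux
Reagents that add atoms: none
Why: Kabalka reduction of an α,β-unsaturated tosylhydrazone: B–H adds to C=N, sulfinate is eliminated, and the allylic diazene loses N2 by retro-ene with 1,3-shift of the C=C (mainly E; any Z isomer or saturated material converges in step 11).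

Step 9
Reactants: 21 5-(benzyloxy)-1-methoxy-2-(methoxymethoxy)-3-[(2E)-pentadec-2-en-1-yl]benzene
Product: 22 4-(benzyloxy)-2-methoxy-6-[(2E)-pentadec-2-en-1-yl]phenol
Conditions: conc. HCl (cat.), MeOH/THF, 40 °C
Reagents that add atoms: none
Why: Acid-catalysed acetal exchange removes the MOM group while the benzyl ether and the isolated 1,2-disubstituted alkene are inert under these mild conditions.

Step 10
Reactants: 22 4-(benzyloxy)-2-methoxy-6-[(2E)-pentadec-2-en-1-yl]phenol; 23 acetic anhydride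
Product: 24 4-(benzyloxy)-2-methoxy-6-[(2E)-pentadec-2-en-1-yl]phenyl acetate
Conditions: Ac2O, pyridine, DMAP (cat.), CH2Cl2, rt
Reagents that add atoms: acetic anhydride, CC(=O)OC(C)=O
Why: DMAP-catalysed acylation of the only free hydroxyl puts the acetate on the hindered phenol.

Step 11
Reactants: 24 4-(benzyloxy)-2-methoxy-6-[(2E)-pentadec-2-en-1-yl]phenyl acetate
Product: 25 4-hydroxy-2-methoxy-6-pentadecylphenyl acetate
Conditions: H2 (1 atm), 10% Pd/C (palladium on carbon), EtOAc, rt
Reagents that add atoms: none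
Why: Catalytic hydrogenation saturates the alkene and hydrogenolyses the benzyl ether in one operation, and the aryl acetate is stable in neutral aprotic solvent; the product has no stereocentre.

**Compound list**
1 | 5-bromovanillin (3-bromo-4-hydroxy-5-methoxybenzaldehyde) | O=Cc1cc(Br)c(O)c(OC)c1 | starting material
2 | chloromethyl methyl ether | COCCl | starting material
3 | 3-bromo-5-methoxy-4-(methoxymethoxy)benzaldehyde | O=Cc1cc(Br)c(OCOC)c(OC)c1 | intermediate
4 | 3-chloroperoxybenzoic acid | O=C(OO)c1cccc(Cl)c1 | starting material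
5 | 3-bromo-5-methoxy-4-(methoxymethoxy)phenyl formate | O=COc1cc(Br)c(OCOC)c(OC)c1 | intermediate (not isolated)
6 | 3-bromo-5-methoxy-4-(methoxymethoxy)phenol | Oc1cc(Br)c(OCOC)c(OC)c1 | intermediate
7 | benzyl bromide | BrCc1ccccc1 | starting material
8 | 5-(benzyloxy)-1-bromo-3-methoxy-2-(methoxymethoxy)benzene | COCOc1c(Br)cc(OCc2ccccc2)cc1OC | intermediate
9 | N,N-dimethylformamide | CN(C)C=O | starting material
10 | [5-(benzyloxy)-3-methoxy-2-(methoxymethoxy)phenyl]lithium | [Li]c1cc(OCc2ccccc2)cc(OC)c1OCOC | intermediate (not isolated)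
11 | 5-(benzyloxy)-3-methoxy-2-(methoxymethoxy)benzaldehyde | O=Cc1cc(OCc2ccccc2)cc(OC)c1OCOC | intermediate
12 | 2-tetradecanone | CCCCCCCCCCCCC(C)=O | starting material
13 | lithium tetradec-1-en-2-olate | C=C(O[Li])CCCCCCCCCCCC | intermediate (not isolated)
14 | rac-1-[5-(benzyloxy)-3-methoxy-2-(methoxymethoxy)phenyl]-1-hydroxypentadecan-3-one (racemic) | CCCCCCCCCCCCC(=O)CC(O)c1cc(OCc2ccccc2)cc(OC)c1OCOC | intermediate
15 | rac-1-[5-(benzyloxy)-3-methoxy-2-(methoxymethoxy)phenyl]-3-oxopentadecyl methanesulfonate (racemic) | CCCCCCCCCCCCC(=O)CC(OS(C)(=O)=O)c1cc(OCc2ccccc2)cc(OC)c1OCOC | intermediate (not isolated)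
16 | (1E)-1-[5-(benzyloxy)-3-methoxy-2-(methoxymethoxy)phenyl]pentadec-1-en-3-one | CCCCCCCCCCCCC(=O)/C=C/c1cc(OCc2ccccc2)cc(OC)c1OCOC | intermediate
17 | 4-methylbenzenesulfonohydrazide | Cc1ccc(cc1)S(=O)(=O)NN | starting material
18 | N'-[(1E)-1-[5-(benzyloxy)-3-methoxy-2-(methoxymethoxy)phenyl]pentadec-1-en-3-ylidene]-4-methylbenzenesulfonohydrazide (C=N geometry not fixed) | CCCCCCCCCCCCC(=NNS(=O)(=O)c1ccc(C)cc1)/C=C/c1cc(OCc2ccccc2)cc(OC)c1OCOC | intermediate
19 | rac-N'-(1,3,2-benzodioxaborol-2-yl)-N'-[(1E)-1-[5-(benzyloxy)-3-methoxy-2-(methoxymethoxy)phenyl]pentadec-1-en-3-yl]-4-methylbenzenesulfonohydrazide (racemic) | CCCCCCCCCCCCC(/C=C/c1cc(OCc2ccccc2)cc(OC)c1OCOC)N(B1Oc2ccccc2O1)NS(=O)(=O)c1ccc(C)cc1 | intermediate (not isolated)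
20 | rac-[(1E)-1-[5-(benzyloxy)-3-methoxy-2-(methoxymethoxy)phenyl]pentadec-1-en-3-yl]diazene (racemic) | CCCCCCCCCCCCC(N=N)/C=C/c1cc(OCc2ccccc2)cc(OC)c1OCOC | intermediate (not isolated)
21 | 5-(benzyloxy)-1-methoxy-2-(methoxymethoxy)-3-[(2E)-pentadec-2-en-1-yl]benzene (mainly E) | CCCCCCCCCCCC/C=C/Cc1cc(OCc2ccccc2)cc(OC)c1OCOC | intermediate
22 | 4-(benzyloxy)-2-methoxy-6-[(2E)-pentadec-2-en-1-yl]phenol | CCCCCCCCCCCC/C=C/Cc1cc(OCc2ccccc2)cc(OC)c1O | intermediate
23 | acetic anhydride | CC(=O)OC(C)=O | starting material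
24 | 4-(benzyloxy)-2-methoxy-6-[(2E)-pentadec-2-en-1-yl]phenyl acetate | CCCCCCCCCCCC/C=C/Cc1cc(OCc2ccccc2)cc(OC)c1OC(C)=O | intermediate
25 | 4-hydroxy-2-methoxy-6-pentadecylphenyl acetate (achiral) | CCCCCCCCCCCCCCCc1cc(O)cc(OC)c1OC(C)=O | target

**Totals**
Total step count: 11. Longest linear sequence: 11 steps (1 to 25).

**Steps most likely to fail, with fallbacks**

Step 8 (reductive deoxygenation of the enone tosylhydrazone; pyrazoline formation or incomplete diazene fragmentation could lower the yield). The fallback sets out from enone 16 and comes back to the route at target 25. Conjugate reduction of 16 with [(Ph3P)CuH]6 in wet toluene, which leaves the benzyl ether intact, gives 1-[5-(benzyloxy)-3-methoxy-2-(methoxymethoxy)phenyl]pentadecan-3-one F1. Wolff–Kishner reduction (N2H4·H2O, KOH, diethylene glycol, 130 then 195 °C) proceeds through [1-[5-(benzyloxy)-3-methoxy-2-(methoxymethoxy)phenyl]pentadecan-3-ylidene]hydrazine F2 to 5-(benzyloxy)-1-methoxy-2-(methoxymethoxy)-3-pentadecylbenzene F3. HCl in MeOH/THF then gives 4-(benzyloxy)-2-methoxy-6-pentadecylphenol F4, Ac2O/pyridine/DMAP gives 4-(benzyloxy)-2-methoxy-6-pentadecylphenyl acetate F5, and hydrogenolysis (H2, Pd/C, EtOAc) gives 25.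

Step 5 (key aldol; a hindered, electron-rich aldehyde, possible retro-aldol and imperfect methyl/methylene enolate selectivity). The fallback sets out from ketone 12 and comes back at aldol 14. Ketone 12 is converted (LDA, Me3SiCl, THF, −78 °C) into the distillable kinetic silyl enol ether 2-(trimethylsilyloxy)tetradec-1-ene F6. A Mukaiyama aldol of F6 with aldehyde 11 (BF3·OEt2, CH2Cl2, −78 °C, aqueous NaHCO3 work-up) then gives 14 with the regiochemistry fixed beforehand.

Step 4 (Br/Li exchange–formylation; butylation of the aryllithium or benzylic deprotonation of the OBn group are possible). The fallback sets out from bromide 8 and comes back at aldehyde 11. Suzuki–Miyaura coupling of 8 with potassium vinyltrifluoroborate (PdCl2(dppf), K2CO3, THF/H2O, reflux) gives 5-(benzyloxy)-1-ethenyl-3-methoxy-2-(methoxymethoxy)benzene F7. Lemieux–Johnson cleavage (OsO4 cat., NaIO4, 2,6-lutidine, dioxane/H2O) then gives 11.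

**Further compounds**
F1 | step 8 | 1-[5-(benzyloxy)-3-methoxy-2-(methoxymethoxy)phenyl]pentadecan-3-one | CCCCCCCCCCCCC(=O)CCc1cc(OCc2ccccc2)cc(OC)c1OCOC
F2 | step 8 | [1-[5-(benzyloxy)-3-methoxy-2-(methoxymethoxy)phenyl]pentadecan-3-ylidene]hydrazine | CCCCCCCCCCCCC(=NN)CCc1cc(OCc2ccccc2)cc(OC)c1OCOC
F3 | step 8 | 5-(benzyloxy)-1-methoxy-2-(methoxymethoxy)-3-pentadecylbenzene | CCCCCCCCCCCCCCCc1cc(OCc2ccccc2)cc(OC)c1OCOC
F4 | step 8 | 4-(benzyloxy)-2-methoxy-6-pentadecylphenol | CCCCCCCCCCCCCCCc1cc(OCc2ccccc2)cc(OC)c1O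
F5 | step 8 | 4-(benzyloxy)-2-methoxy-6-pentadecylphenyl acetate | CCCCCCCCCCCCCCCc1cc(OCc2ccccc2)cc(OC)c1OC(C)=O
F6 | step 5 | 2-(trimethylsilyloxy)tetradec-1-ene | C=C(O[Si](C)(C)C)CCCCCCCCCCCC
F7 | step 4 | 5-(benzyloxy)-1-ethenyl-3-methoxy-2-(methoxymethoxy)benzene | C=Cc1cc(OCc2ccccc2)cc(OC)c1OCOC
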